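## Retrosynthetic overview

1. Target 30 ⇐ andrograpanin 29 (O-acetylation) ⇐ iodide 23 + 3-(phenylsulfanyl)oxolan-2-one 25 (enolate alkylation forms C12–C13; sulfoxide elimination gives the butenolide).
2. C4 quaternary centre ⇐ equatorial C-methylation of the enolate of bicyclic aldehyde 18, then CHO → CH2OH.
3. Decalin 18 ⇐ acyclic aldehyde 16 by one new organocatalytic SOMO bicyclization: ring A closes first (C4–C5), ring B second (C10–C9), and the allylsilane ends the cascade as the C8 exocyclic methylene; this sets C5, C9 and C10.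
4. Aldehyde 16 ⇐ bromide 1 + aldehyde 2 by two Johnson–Claisen rearrangements (both trisubstituted alkene geometries) and a two-carbon nitrile homologation.

Assumption: positions are named with labdane numbering (C4 carries CH3-18 and CH2OAc-19, C10 carries CH3-20, C8 the methylene C17, C9 the side chain), and the SMILES is read as the ent-labdane (4R,5S,9R,10S), i.e. 19-O-acetylandrograpanin.

## Route

Step 1
Reactants: 1 (2-bromoprop-2-en-1-yl)trimethylsilane; 2 3-[(tert-butyldimethylsilyl)oxy]propanal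
Product: 4 racemic 5-[(tert-butyldimethylsilyl)oxy]-2-[(trimethylsilyl)methyl]pent-1-en-3-ol, via vinyllithium 3 (not isolated)
Conditions: t-BuLi (2.1 equiv), Et2O, −78 °C; then 2, −78 °C; H2O
Reagents that add atoms: none
Why: Bromine–lithium exchange gives the 2-lithioallylsilane, which adds 1,2 to the aldehyde (organolithium carbonyl addition); the carbinol centre is racemic and is destroyed in step 2.

Step 2
Reactants: 4 racemic 5-[(tert-butyldimethylsilyl)oxy]-2-[(trimethylsilyl)methyl]pent-1-en-3-ol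
Product: 6 ethyl (4Z)-7-[(tert-butyldimethylsilyl)oxy]-4-[(trimethylsilyl)methyl]hept-4-enoate, via ketene acetal 5 (not isolated)
Conditions: CH3C(OEt)3 (6 equiv), EtCO2H (5 mol%), 140 °C, EtOH distilled off
Reagents that add atoms: triethyl orthoacetate CC(OCC)(OCC)OCC
Why: Johnson–Claisen rearrangement through a chair transition state with the CH2CH2OSi chain equatorial places C11 trans to C7 on the new trisubstituted allylsilane alkene and adds the C6–C5 ester arm.

Step 3
Reactants: 6 ethyl (4Z)-7-[(tert-butyldimethylsilyl)oxy]-4-[(trimethylsilyl)methyl]hept-4-enoate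
Product: 8 (4Z)-7-[(tert-butyldimethylsilyl)oxy]-4-[(trimethylsilyl)methyl]hept-4-enal, via aluminium hemiacetal 7 (not isolated)
Conditions: i-Bu2AlH (1.05 equiv), CH2Cl2, −78 °C; aq. potassium sodium tartrate
Reagents that add atoms: none
Why: Partial hydride reduction of the ester stops at the tetrahedral aluminium hemiacetal at −78 °C, which releases the aldehyde on work-up.

Step 4
Reactants: 8 (4Z)-7-[(tert-butyldimethylsilyl)oxy]-4-[(trimethylsilyl)methyl]hept-4-enal
Product: 9 racemic (6Z)-9-[(tert-butyldimethylsilyl)oxy]-2-methyl-6-[(trimethylsilyl)methyl]nona-1,6-dien-3-ol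
Conditions: CH2=C(CH3)MgBr (1.3 equiv), THF, −78 to 0 °C; H2O
Reagents that add atoms: isopropenylmagnesium bromide CC(=C)[Mg]Br
Why: Grignard 1,2-addition gives the second 2-substituted allylic alcohol; its racemic carbinol centre is destroyed in step 5.

Step 5
Reactants: 9 racemic (6Z)-9-[(tert-butyldimethylsilyl)oxy]-2-methyl-6-[(trimethylsilyl)methyl]nona-1,6-dien-3-ol
Product: 11 ethyl (4E,8Z)-11-[(tert-butyldimethylsilyl)oxy]-4-methyl-8-[(trimethylsilyl)methyl]undeca-4,8-dienoate, via ketene acetal 10 (not isolated)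
Conditions: CH3C(OEt)3 (6 equiv), EtCO2H (5 mol%), 140 °C, EtOH distilled off
Reagents that add atoms: triethyl orthoacetate CC(OCC)(OCC)OCC
Why: A second Johnson–Claisen rearrangement (chair transition state, chain equatorial) gives the (E)-C5=C10 alkene required for the trans ring fusion and adds C1–C3.

Step 6
Reactants: 11 ethyl (4E,8Z)-11-[(tert-butyldimethylsilyl)oxy]-4-methyl-8-[(trimethylsilyl)methyl]undeca-4,8-dienoate
Product: 12 (4E,8Z)-11-[(tert-butyldimethylsilyl)oxy]-4-methyl-8-[(trimethylsilyl)methyl]undeca-4,8-dien-1-ol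
Conditions: LiAlH4 (0.75 equiv), Et2O, 0 °C; H2O, aq. NaOH
Reagents that add atoms: none
Why: Hydride reduction of the ester to the primary alcohol; the silyl ether, the alkenes and the allylsilane are inert.

Step 7
Reactants: 12 (4E,8Z)-11-[(tert-butyldimethylsilyl)oxy]-4-methyl-8-[(trimethylsilyl)methyl]undeca-4,8-dien-1-ol
Product: 13 (4E,8Z)-11-[(tert-butyldimethylsilyl)oxy]-4-methyl-8-[(trimethylsilyl)methyl]undeca-4,8-dien-1-yl 4-methylbenzenesulfonate
Conditions: TsCl (1.3 equiv), Et3N (2 equiv), 4-(dimethylamino)pyridine (5 mol%), CH2Cl2, 0 °C to rt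
Reagents that add atoms: 4-methylbenzenesulfonyl chloride Cc1ccc(cc1)S(=O)(=O)Cl
Why: Sulfonylation activates the primary alcohol without an electrophilic halogen source that would attack the allylsilane.

Step 8
Reactants: 13 (4E,8Z)-11-[(tert-butyldimethylsilyl)oxy]-4-methyl-8-[(trimethylsilyl)methyl]undeca-4,8-dien-1-yl 4-methylbenzenesulfonate
Product: 14 (6E,10Z)-13-[(tert-butyldimethylsilyl)oxy]-6-methyl-10-[(trimethylsilyl)methyl]trideca-6,10-dienenitrile
Conditions: CH3CN (3 equiv), n-BuLi (2.8 equiv), THF, −78 °C; then 13, −78 °C to rt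
Reagents that add atoms: acetonitrile CC#N
Why: SN2 alkylation of lithiated acetonitrile by the primary tosylate adds C4 and C19.

Step 9
Reactants: 14 (6E,10Z)-13-[(tert-butyldimethylsilyl)oxy]-6-methyl-10-[(trimethylsilyl)methyl]trideca-6,10-dienenitrile
Product: 16 (6E,10Z)-13-[(tert-butyldimethylsilyl)oxy]-6-methyl-10-[(trimethylsilyl)methyl]trideca-6,10-dienal, via aluminium aldimine 15 (not isolated)
Conditions: i-Bu2AlH (1.3 equiv), toluene, −78 °C; then aq. tartrate buffer (pH 4.5), 0 °C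
Reagents that add atoms: water O (aldehyde oxygen, from hydrolysis of the aldimine)
Why: Hydride reduction of the nitrile stops at the N-aluminio aldimine, and mildly acidic hydrolysis gives the aldehyde without protodesilylation.

Step 10
Reactants: 16 (6E,10Z)-13-[(tert-butyldimethylsilyl)oxy]-6-methyl-10-[(trimethylsilyl)methyl]trideca-6,10-dienal
Product: 18 (1S,4aR,5R,8aR)-5-{2-[(tert-butyldimethylsilyl)oxy]ethyl}-4a-methyl-6-methylidenedecahydronaphthalene-1-carbaldehyde, via enamine 17 (not isolated)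
Conditions: (2R,5R)-5-benzyl-2-tert-butyl-3-methylimidazolidin-4-one trifluoroacetate (20 mol%), (NH4)2Ce(NO3)6 (2.5 equiv), NaHCO3 (3 equiv), H2O (2 equiv), 1,2-dimethoxyethane (0.02 M), −20 °C, 24 h
Reagents that add atoms: water O (carbonyl oxygen, through iminium hydrolysis)
Why: Proposed new method: an enantioselective SOMO (singly occupied molecular orbital) enamine-oxidation bicyclization terminated by an allylsilane, in which tetravalent cerium oxidizes the chiral enamine to a 3π-electron radical cation that adds 6-endo to the (E)-C5=C10 alkene through a chair on the face left open by the benzyl group (forms C4–C5, sets C5), the tertiary C10 radical (or the cation after a second oxidation) closes ring B 6-endo on the allylsilane through a second chair (forms C10–C9, sets C10 and C9 with H-5 and CH3-20 trans and the C9 chain equatorial), and oxidation of the β-silyl radical with loss of the silyl group leaves only the exocyclic C8=C17 alkene; the closest known reactions are the imidazolidinone SOMO polyene cyclizations that end on arenes and the SOMO α-allylation of aldehydes by allylsilanes, two reactivities that have not been combined in one cascade, and the (2R,5R) catalyst is chosen from the accepted facial-shielding model to give the ent series.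

Step 11
Reactants: 18 (1S,4aR,5R,8aR)-5-{2-[(tert-butyldimethylsilyl)oxy]ethyl}-4a-methyl-6-methylidenedecahydronaphthalene-1-carbaldehyde
Product: 20 (1R,4aS,5R,8aS)-5-{2-[(tert-butyldimethylsilyl)oxy]ethyl}-1,4a-dimethyl-6-methylidenedecahydronaphthalene-1-carbaldehyde, via potassium enolate 19 (not isolated)
Conditions: KOt-Bu (1.5 equiv), THF, 0 °C; then CH3I (5 equiv), 0 °C to rt
Reagents that add atoms: iodomethane CI
Why: Aldehyde enolate C-alkylation: the exocyclic enolate is attacked by CH3I along the equatorial trajectory, away from the axial C10 methyl, so the new methyl is equatorial and the formyl group axial and cis to CH3-20, which sets C4 whatever the C4 configuration of 18.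

Step 12
Reactants: 20 (1R,4aS,5R,8aS)-5-{2-[(tert-butyldimethylsilyl)oxy]ethyl}-1,4a-dimethyl-6-methylidenedecahydronaphthalene-1-carbaldehyde
Product: 21 [(1R,4aS,5R,8aS)-5-{2-[(tert-butyldimethylsilyl)oxy]ethyl}-1,4a-dimethyl-6-methylidenedecahydronaphthalen-1-yl]methanol
Conditions: NaBH4 (1 equiv), MeOH, 0 °C
Reagents that add atoms: none
Why: Borohydride reduction of the neopentyl aldehyde to the C19 alcohol; no stereocentre is formed or touched.

Step 13
Reactants: 21 [(1R,4aS,5R,8aS)-5-{2-[(tert-butyldimethylsilyl)oxy]ethyl}-1,4a-dimethyl-6-methylidenedecahydronaphthalen-1-yl]methanol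
Product: 22 2-[(1R,4aS,5R,8aS)-5-(hydroxymethyl)-5,8a-dimethyl-2-methylidenedecahydronaphthalen-1-yl]ethan-1-ol
Conditions: Bu4NF (1.5 equiv), THF, rt; H2O
Reagents that add atoms: none
Why: Fluoride-mediated cleavage of the primary silyl ether (desilylation).

Step 14
Reactants: 22 2-[(1R,4aS,5R,8aS)-5-(hydroxymethyl)-5,8a-dimethyl-2-methylidenedecahydronaphthalen-1-yl]ethan-1-ol
Product: 23 [(1R,4aS,5R,8aS)-5-(2-iodoethyl)-1,4a-dimethyl-6-methylidenedecahydronaphthalen-1-yl]methanol
Conditions: PPh3 (1.15 equiv), I2 (1.15 equiv), imidazole (2.5 equiv), CH2Cl2, 0 °C, 22 added last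
Reagents that add atoms: iodine II
Why: Appel-type iodination is selective for the unhindered C12 alcohol because SN2 displacement at the neopentyl C19 carbinol is too slow.

Step 15
Reactants: 24 racemic 3-bromooxolan-2-one
Product: 25 racemic 3-(phenylsulfanyl)oxolan-2-one
Conditions: PhSH (1.05 equiv), Et3N (1.2 equiv), CH2Cl2, 0 °C to rt
Reagents that add atoms: benzenethiol Sc1ccccc1
Why: SN2 displacement of the α-bromide by thiolate gives the sulfur-activated lactone.

Step 16
Reactants: 23 [(1R,4aS,5R,8aS)-5-(2-iodoethyl)-1,4a-dimethyl-6-methylidenedecahydronaphthalen-1-yl]methanol; 25 racemic 3-(phenylsulfanyl)oxolan-2-one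
Product: 27 3-{2-[(1R,4aS,5R,8aS)-5-(hydroxymethyl)-5,8a-dimethyl-2-methylidenedecahydronaphthalen-1-yl]ethyl}-3-(phenylsulfanyl)oxolan-2-one (both epimers at the lactone carbon), via lithium enolate 26 (not isolated)
Conditions: 25 (1.5 equiv), LiN(SiMe3)2 (1.4 equiv), THF, −78 °C; then 23, HMPA (3 equiv), −78 °C to rt
Reagents that add atoms: none
Why: SN2 alkylation of the preformed sulfur-stabilized lactone enolate by the primary iodide forms C12–C13; the enolate is too weakly basic to deprotonate the hindered alcohol, and the new centre is erased in step 17.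

Step 17
Reactants: 27 3-{2-[(1R,4aS,5R,8aS)-5-(hydroxymethyl)-5,8a-dimethyl-2-methylidenedecahydronaphthalen-1-yl]ethyl}-3-(phenylsulfanyl)oxolan-2-one
Product: 29 andrograpanin: 3-{2-[(1R,4aS,5R,8aS)-5-(hydroxymethyl)-5,8a-dimethyl-2-methylidenedecahydronaphthalen-1-yl]ethyl}furan-2(5H)-one, via sulfoxide 28 (not isolated)
Conditions: mCPBA (1.0 equiv), CH2Cl2, −78 °C; then toluene, CaCO3, 110 °C
Reagents that add atoms: none
Why: Sulfur is oxidized far faster than the 1,1-disubstituted alkene at −78 °C, and thermal syn-elimination of the sulfoxide toward the ring CH2 gives the conjugated endocyclic butenolide (sulfoxide pyrolysis).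

Step 18
Reactants: 29 andrograpanin
Product: 30 [(1R,4aS,5R,8aS)-1,4a-dimethyl-6-methylidene-5-[2-(2-oxo-2,5-dihydrofuran-3-yl)ethyl]decahydronaphthalen-1-yl]methyl acetate
Conditions: Ac2O (3 equiv), pyridine (5 equiv), 4-(dimethylamino)pyridine (10 mol%), CH2Cl2, rt
Reagents that add atoms: acetic anhydride CC(=O)OC(C)=O
Why: Nucleophile-catalysed acylation of the primary neopentyl alcohol gives the target acetate.

## Compound list

1 | (2-bromoprop-2-en-1-yl)trimethylsilane | C=C(Br)C[Si](C)(C)C | starting material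
2 | 3-[(tert-butyldimethylsilyl)oxy]propanal | O=CCCO[Si](C)(C)C(C)(C)C | starting material
3 | [3-(trimethylsilyl)prop-1-en-2-yl]lithium | [Li]C(=C)C[Si](C)(C)C | intermediate
4 | racemic 5-[(tert-butyldimethylsilyl)oxy]-2-[(trimethylsilyl)methyl]pent-1-en-3-ol | C=C(C[Si](C)(C)C)C(O)CCO[Si](C)(C)C(C)(C)C | intermediate
5 | mixed ketene acetal (1-ethoxyethenyl ether of 4) | C=C(OCC)OC(CCO[Si](C)(C)C(C)(C)C)C(=C)C[Si](C)(C)C | intermediate
6 | ethyl (4Z)-7-[(tert-butyldimethylsilyl)oxy]-4-[(trimethylsilyl)methyl]hept-4-enoate | CCOC(=O)CC/C(C[Si](C)(C)C)=C/CCO[Si](C)(C)C(C)(C)C | intermediate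
7 | O-diisobutylaluminio ethyl hemiacetal of 8 | CCOC(O[Al](CC(C)C)CC(C)C)CC/C(C[Si](C)(C)C)=C/CCO[Si](C)(C)C(C)(C)C | intermediate
8 | (4Z)-7-[(tert-butyldimethylsilyl)oxy]-4-[(trimethylsilyl)methyl]hept-4-enal | O=CCC/C(C[Si](C)(C)C)=C/CCO[Si](C)(C)C(C)(C)C | intermediate
9 | racemic (6Z)-9-[(tert-butyldimethylsilyl)oxy]-2-methyl-6-[(trimethylsilyl)methyl]nona-1,6-dien-3-ol | C=C(C)C(O)CC/C(C[Si](C)(C)C)=C/CCO[Si](C)(C)C(C)(C)C | intermediate
10 | mixed ketene acetal (1-ethoxyethenyl ether of 9) | C=C(OCC)OC(CC/C(C[Si](C)(C)C)=C/CCO[Si](C)(C)C(C)(C)C)C(C)=C | intermediate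
11 | ethyl (4E,8Z)-11-[(tert-butyldimethylsilyl)oxy]-4-methyl-8-[(trimethylsilyl)methyl]undeca-4,8-dienoate | CCOC(=O)CC/C(C)=C/CC/C(C[Si](C)(C)C)=C/CCO[Si](C)(C)C(C)(C)C | intermediate
12 | (4E,8Z)-11-[(tert-butyldimethylsilyl)oxy]-4-methyl-8-[(trimethylsilyl)methyl]undeca-4,8-dien-1-ol | OCCC/C(C)=C/CC/C(C[Si](C)(C)C)=C/CCO[Si](C)(C)C(C)(C)C | intermediate
13 | (4E,8Z)-11-[(tert-butyldimethylsilyl)oxy]-4-methyl-8-[(trimethylsilyl)methyl]undeca-4,8-dien-1-yl 4-methylbenzenesulfonate | Cc1ccc(cc1)S(=O)(=O)OCCC/C(C)=C/CC/C(C[Si](C)(C)C)=C/CCO[Si](C)(C)C(C)(C)C | intermediate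
14 | (6E,10Z)-13-[(tert-butyldimethylsilyl)oxy]-6-methyl-10-[(trimethylsilyl)methyl]trideca-6,10-dienenitrile | N#CCCCC/C(C)=C/CC/C(C[Si](C)(C)C)=C/CCO[Si](C)(C)C(C)(C)C | intermediate
15 | N-(diisobutylaluminio) aldimine of 16 | CC(C)C[Al](CC(C)C)N=CCCCC/C(C)=C/CC/C(C[Si](C)(C)C)=C/CCO[Si](C)(C)C(C)(C)C | intermediate
16 | (6E,10Z)-13-[(tert-butyldimethylsilyl)oxy]-6-methyl-10-[(trimethylsilyl)methyl]trideca-6,10-dienal | O=CCCCC/C(C)=C/CC/C(C[Si](C)(C)C)=C/CCO[Si](C)(C)C(C)(C)C | intermediate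
17 | (E)-enamine of 16 with (2R,5R)-5-benzyl-2-tert-butyl-3-methylimidazolidin-4-one (N1-alkenyl) | CN1[C@H](C(C)(C)C)N(/C=C/CCC/C(C)=C/CC/C(C[Si](C)(C)C)=C/CCO[Si](C)(C)C(C)(C)C)[C@H](Cc2ccccc2)C1=O | intermediate
18 | (1S,4aR,5R,8aR)-5-{2-[(tert-butyldimethylsilyl)oxy]ethyl}-4a-methyl-6-methylidenedecahydronaphthalene-1-carbaldehyde (trans-decalin, formyl equatorial) | C=C1CC[C@@H]2[C@@H](C=O)CCC[C@@]2(C)[C@@H]1CCO[Si](C)(C)C(C)(C)C | intermediate
19 | potassium enolate of 18 (exocyclic C4=C19 enolate) | C=C1CC[C@@H]2C(=C[O-])CCC[C@@]2(C)[C@@H]1CCO[Si](C)(C)C(C)(C)C.[K+] | intermediate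
20 | (1R,4aS,5R,8aS)-5-{2-[(tert-butyldimethylsilyl)oxy]ethyl}-1,4a-dimethyl-6-methylidenedecahydronaphthalene-1-carbaldehyde | C=C1CC[C@@H]2[C@](C)(C=O)CCC[C@@]2(C)[C@@H]1CCO[Si](C)(C)C(C)(C)C | intermediate
21 | [(1R,4aS,5R,8aS)-5-{2-[(tert-butyldimethylsilyl)oxy]ethyl}-1,4a-dimethyl-6-methylidenedecahydronaphthalen-1-yl]methanol | C=C1CC[C@@H]2[C@](C)(CO)CCC[C@@]2(C)[C@@H]1CCO[Si](C)(C)C(C)(C)C | intermediate
22 | 2-[(1R,4aS,5R,8aS)-5-(hydroxymethyl)-5,8a-dimethyl-2-methylidenedecahydronaphthalen-1-yl]ethan-1-ol | C=C1CC[C@@H]2[C@](C)(CO)CCC[C@@]2(C)[C@@H]1CCO | intermediate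
23 | [(1R,4aS,5R,8aS)-5-(2-iodoethyl)-1,4a-dimethyl-6-methylidenedecahydronaphthalen-1-yl]methanol | C=C1CC[C@@H]2[C@](C)(CO)CCC[C@@]2(C)[C@@H]1CCI | intermediate
24 | racemic 3-bromooxolan-2-one (α-bromo-γ-butyrolactone) | BrC1CCOC1=O | starting material
25 | racemic 3-(phenylsulfanyl)oxolan-2-one | O=C1OCCC1Sc1ccccc1 | intermediate
26 | lithium enolate of 25 | [Li+].[O-]C1=C(Sc2ccccc2)CCO1 | intermediate
27 | 3-{2-[(1R,4aS,5R,8aS)-5-(hydroxymethyl)-5,8a-dimethyl-2-methylidenedecahydronaphthalen-1-yl]ethyl}-3-(phenylsulfanyl)oxolan-2-one (both epimers at the lactone carbon) | C=C1CC[C@@H]2[C@](C)(CO)CCC[C@@]2(C)[C@@H]1CCC1(Sc2ccccc2)CCOC1=O | intermediate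
28 | 3-(benzenesulfinyl)-3-{2-[(1R,4aS,5R,8aS)-5-(hydroxymethyl)-5,8a-dimethyl-2-methylidenedecahydronaphthalen-1-yl]ethyl}oxolan-2-one (isomer mixture) | C=C1CC[C@@H]2[C@](C)(CO)CCC[C@@]2(C)[C@@H]1CCC1(S(=O)c2ccccc2)CCOC1=O | intermediate
29 | andrograpanin: 3-{2-[(1R,4aS,5R,8aS)-5-(hydroxymethyl)-5,8a-dimethyl-2-methylidenedecahydronaphthalen-1-yl]ethyl}furan-2(5H)-one | C=C1CC[C@@H]2[C@](C)(CO)CCC[C@@]2(C)[C@@H]1CCC1=CCOC1=O | intermediate
30 | [(1R,4aS,5R,8aS)-1,4a-dimethyl-6-methylidene-5-[2-(2-oxo-2,5-dihydrofuran-3-yl)ethyl]decahydronaphthalen-1-yl]methyl acetate | C=C1CC[C@@H]2[C@](C)(COC(C)=O)CCC[C@@]2(C)[C@@H]1CCC1=CCOC1=O | target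

## Step count and risks

Total step count: 18. Longest linear sequence: 17 (steps 1–14 and 16–18; step 15 is a one-step side branch).

Three steps most likely to fail:

**Step 10 (the proposed new step).** Likely failure modes are direct oxidation or protodesilylation of the electron-rich allylsilane, nitrate capture at C10 before ring B closes, and insufficient enantioselectivity. The fallback uses known chemistry, an auxiliary-controlled oxidative radical polyene cyclization; it sets out from ester 11 and comes back at alcohol 21. (1R,2S,5R)-8-Phenylmenthol (the auxiliary enantiomer expected to give the ent series) is acetylated with Ac2O and pyridine to (1R,2S,5R)-8-phenylmenthyl acetate F1. The lithium enolate of this acetate (LiN(i-Pr)2, 2.2 equiv, THF, −78 °C) is acylated by 11 in a crossed Claisen condensation to give the acyclic β-keto ester F2. Treatment with Mn(OAc)3·2H2O (2.2 equiv, trivalent manganese) and Yb(OTf)3 in CF3CH2OH at −5 °C closes both rings; the auxiliary shields one face of the keto ester radical, and the β-silyl radical at C8 is oxidized with loss of the silyl group, giving the bicyclic β-keto ester F3. NaH and CH3OCH2Cl convert it into the methoxymethyl enol ether F4. Li in liquid NH3/THF at −78 °C followed by CH3I removes the C3 oxygen and methylates the C4 ester enolate from the equatorial side, giving the C4-methylated 8-phenylmenthyl ester F5 with the ester axial. LiAlH4 in refluxing THF then reduces the hindered ester to 21.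

**Step 11.** The risks are O-methylation and incomplete facial selectivity in the alkylation of the aldehyde enolate. The fallback changes to the ester enolate; it sets out from aldehyde 18 and comes back at alcohol 21. Pinnick oxidation (NaClO2, NaH2PO4, 2-methylbut-2-ene, t-BuOH/H2O) gives carboxylic acid F6. Me3SiCHN2 in toluene/MeOH gives methyl ester F7. LiN(i-Pr)2 in THF at −78 °C followed by CH3I and HMPA gives the C4-methylated methyl ester F8 (equatorial attack, axial CO2CH3). LiAlH4 in refluxing Et2O gives 21.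

**Step 5.** The trisubstituted allylsilane may protodesilylate under the hot, weakly acidic Claisen conditions, or the alkene geometry may erode. The fallback builds the C5=C10 alkene by olefination and the C1–C2 bond by enolate alkylation; it sets out from aldehyde 8 and comes back at ester 11. Wittig reaction with Ph3P=C(CH3)CO2Et (CH2Cl2, rt) gives the (E)-enoate F9. i-Bu2AlH (2.2 equiv, CH2Cl2, −78 °C) gives allylic alcohol F10. CBr4 and PPh3 (CH2Cl2, 0 °C) give allylic bromide F11. Alkylation of the lithium enolate of ethyl acetate (LiN(i-Pr)2, EtOAc, THF/HMPA, −78 °C) with this bromide gives 11.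

## Further compounds

F1 | step 10 | (1R,2S,5R)-5-methyl-2-(2-phenylpropan-2-yl)cyclohexyl acetate | C[C@@H]1CC[C@H]([C@@H](C1)OC(C)=O)C(C)(C)c1ccccc1
F2 | step 10 | (1R,2S,5R)-5-methyl-2-(2-phenylpropan-2-yl)cyclohexyl (6E,10Z)-13-[(tert-butyldimethylsilyl)oxy]-6-methyl-3-oxo-10-[(trimethylsilyl)methyl]trideca-6,10-dienoate | C[C@@H]1CC[C@H]([C@@H](C1)OC(=O)CC(=O)CC/C(C)=C/CC/C(C[Si](C)(C)C)=C/CCO[Si](C)(C)C(C)(C)C)C(C)(C)c1ccccc1
F3 | step 10 | (1R,2S,5R)-8-phenylmenthyl (4aR,5R,8aR)-5-{2-[(tert-butyldimethylsilyl)oxy]ethyl}-4a-methyl-6-methylidene-2-oxodecahydronaphthalene-1-carboxylate (C1 epimerizable) | C=C1CC[C@@H]2C(C(=O)O[C@@H]3C[C@H](C)CC[C@H]3C(C)(C)c4ccccc4)C(=O)CC[C@@]2(C)[C@@H]1CCO[Si](C)(C)C(C)(C)C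
F4 | step 10 | methoxymethyl enol ether of F3 (2-(methoxymethoxy)-1,2-ene; trans-decalin stereocentres as in F3) | C=C1CC[C@@H]2C(C(=O)O[C@@H]3C[C@H](C)CC[C@H]3C(C)(C)c4ccccc4)=C(OCOC)CC[C@@]2(C)[C@@H]1CCO[Si](C)(C)C(C)(C)C
F5 | step 10 | (1R,2S,5R)-8-phenylmenthyl ester of the C19 acid corresponding to 21 (C4 methyl equatorial, ester axial; C3 is CH2) | C=C1CC[C@@H]2[C@](C)(C(=O)O[C@@H]3C[C@H](C)CC[C@H]3C(C)(C)c4ccccc4)CCC[C@@]2(C)[C@@H]1CCO[Si](C)(C)C(C)(C)C
F6 | step 11 | (1S,4aR,5R,8aR)-5-{2-[(tert-butyldimethylsilyl)oxy]ethyl}-4a-methyl-6-methylidenedecahydronaphthalene-1-carboxylic acid | C=C1CC[C@@H]2[C@@H](C(=O)O)CCC[C@@]2(C)[C@@H]1CCO[Si](C)(C)C(C)(C)C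
F7 | step 11 | methyl (1S,4aR,5R,8aR)-5-{2-[(tert-butyldimethylsilyl)oxy]ethyl}-4a-methyl-6-methylidenedecahydronaphthalene-1-carboxylate | C=C1CC[C@@H]2[C@@H](C(=O)OC)CCC[C@@]2(C)[C@@H]1CCO[Si](C)(C)C(C)(C)C
F8 | step 11 | methyl (1R,4aS,5R,8aS)-5-{2-[(tert-butyldimethylsilyl)oxy]ethyl}-1,4a-dimethyl-6-methylidenedecahydronaphthalene-1-carboxylate | C=C1CC[C@@H]2[C@](C)(C(=O)OC)CCC[C@@]2(C)[C@@H]1CCO[Si](C)(C)C(C)(C)C
F9 | step 5 | ethyl (2E,6Z)-9-[(tert-butyldimethylsilyl)oxy]-2-methyl-6-[(trimethylsilyl)methyl]nona-2,6-dienoate | CCOC(=O)/C(C)=C/CC/C(C[Si](C)(C)C)=C/CCO[Si](C)(C)C(C)(C)C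
F10 | step 5 | (2E,6Z)-9-[(tert-butyldimethylsilyl)oxy]-2-methyl-6-[(trimethylsilyl)methyl]nona-2,6-dien-1-ol | OC/C(C)=C/CC/C(C[Si](C)(C)C)=C/CCO[Si](C)(C)C(C)(C)C
F11 | step 5 | {[(3Z,7E)-9-bromo-8-methyl-4-[(trimethylsilyl)methyl]nona-3,7-dien-1-yl]oxy}(tert-butyl)dimethylsilane | BrC/C(C)=C/CC/C(C[Si](C)(C)C)=C/CCO[Si](C)(C)C(C)(C)C
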